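**Retrosynthetic overview**

1. Only the 1,4-dioxane ring is built. Rings A, B and C arrive intact in quercetin and the guaiacyl ring in O-benzyl-4-bromoguaiacol. Locants of the C6–C3 unit: C7'' benzylic, C8'' central, C9'' the CH2OH carbon.
2. Last bond, O4'–C7'': intramolecular oxa-1,6-addition of the 4'-OH to the p-quinone methide that 3'-O/C8'' phenol coupling of quercetin with coniferyl alcohol would give in the plant. Here it is generated by DDQ dehydrogenation of a saturated C7'' methylene, and C7'' settles trans to C8'' by equilibration.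
3. O3'–C8'' bond: Mitsunobu inversion of an (R)-carbinol by the 3'-OH of 3,7,4'-tri-O-MOM-quercetin. This replaces the racemic radical coupling, which on a flavonol favours the 4'-O–C8'' regioisomer, and fixes the only independent stereocentre.
4. (R)-Carbinol: Cu-catalysed opening of (R)-benzyl glycidyl ether by the aryl Grignard reagent.
5. Order of ring formation: no ring is formed until the final step, where dioxane closure and global MOM removal occur in one flask.

Assumption: 1-(benzyloxy)-4-bromo-2-methoxybenzene and (R)-benzyl glycidyl ether are bought as catalogue items.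

**Route**

Step 1
Reactants: 1 quercetin
Product: 2 3,7,4'-tri-O-(methoxymethyl)quercetin (3'-OH and 5-OH free)
Conditions: MOMCl (3.3 equiv), K2CO3 (4 equiv), acetone, 0 °C → rt
Reagents that add atoms: chloromethyl methyl ether (MOMCl), COCCl
Why: Williamson-type O-alkylation under acidity control etherifies the three most acidic hydroxyls (7, 4', 3) and leaves the least acidic ring B hydroxyl (3') and the chelated 5-OH free, by analogy with the tribenzylation of quercetin, which gives the 3,7,4'-triether; no stereocentre is formed.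

Step 2
Reactants: 3 1-(benzyloxy)-4-bromo-2-methoxybenzene; 4 (R)-benzyl glycidyl ether
Product: 6 (2R)-1-(benzyloxy)-3-[4-(benzyloxy)-3-methoxyphenyl]propan-2-ol, via arylmagnesium bromide 5 (not isolated)
Conditions: Mg, THF, 50 °C; then 4, CuI (10 mol %), THF, −30 → 0 °C; 1 M HCl work-up
Reagents that add atoms: none
Why: Grignard formation followed by CuI-catalysed SN2 opening of the terminal epoxide at its unsubstituted carbon leaves the stereocentre of 4 untouched, so the (R)-carbinol is obtained with the ee of the glycidyl ether.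

Step 3
Reactants: 2 3,7,4'-tri-O-(methoxymethyl)quercetin; 6 (2R)-1-(benzyloxy)-3-[4-(benzyloxy)-3-methoxyphenyl]propan-2-ol
Product: 7 3'-O-[(2S)-1-(benzyloxy)-3-(4-(benzyloxy)-3-methoxyphenyl)propan-2-yl]-3,7,4'-tri-O-(methoxymethyl)quercetin
Conditions: PPh3, DIAD, THF, 0 °C → rt
Reagents that add atoms: none
Why: In this Mitsunobu etherification the only free non-chelated phenol of 2 (3'-OH) displaces the activated secondary alcohol by SN2 with inversion, giving the (S)-configured C8''–O3' ether, which has the spatial arrangement of C8'' in the target.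

Step 4
Reactants: 7 3'-O-[(2S)-1-(benzyloxy)-3-(4-(benzyloxy)-3-methoxyphenyl)propan-2-yl]-3,7,4'-tri-O-(methoxymethyl)quercetin
Product: 8 3'-O-[(2S)-1-hydroxy-3-(4-hydroxy-3-methoxyphenyl)propan-2-yl]-3,7,4'-tri-O-(methoxymethyl)quercetin
Conditions: H2 (1 atm), Pd(OH)2/C, EtOAc–MeOH, rt
Reagents that add atoms: none
Why: Catalytic hydrogenolysis removes the aryl and the primary alkyl benzyl ether, while the MOM ethers, the chromone and the non-benzylic C8''–O3' bond are inert and the stereocentre is untouched.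

Step 5
Reactants: 8 3'-O-[(2S)-1-hydroxy-3-(4-hydroxy-3-methoxyphenyl)propan-2-yl]-3,7,4'-tri-O-(methoxymethyl)quercetin
Product: 12 (7''R,8''R)-2,3-dehydroisosilybin-type flavonolignan (target), via MOM-protected quinone methide 9 (not isolated), via benzylic methyl ether 10 (not isolated), via free-phenol quinone methide 11 (not isolated)
Conditions: DDQ (1.0 equiv), CH2Cl2–MeOH 4:1, 0 °C; then conc. HCl (to ca. 2 M), MeOH, 50 °C
Reagents that add atoms: none
Why: DDQ dehydrogenation of the 4-alkylguaiacol (the only oxidisable phenol while the flavonol is masked) gives p-quinone methide 9, held as its methanol adduct 10; HCl then cleaves the three MOM ethers and re-ionises the benzylic ether to quinone methide 11, the same species the biosynthetic coupling would give, and the freed 4'-OH closes the dioxane by reversible intramolecular oxa-1,6-addition (quinone methide cyclisation), which sets C7'' trans to the fixed C8'' under thermodynamic control to give the (7''R,8''R) product.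

**Compound list**

1 | quercetin (3,3',4',5,7-pentahydroxyflavone) | O=c1c(O)c(-c2ccc(O)c(O)c2)oc2cc(O)cc(O)c12 | starting material
2 | 3,7,4'-tri-O-(methoxymethyl)quercetin; 5-hydroxy-2-[3-hydroxy-4-(methoxymethoxy)phenyl]-3,7-bis(methoxymethoxy)-4H-chromen-4-one | COCOc1ccc(-c2oc3cc(OCOC)cc(O)c3c(=O)c2OCOC)cc1O | intermediate
3 | 1-(benzyloxy)-4-bromo-2-methoxybenzene | COc1cc(Br)ccc1OCc1ccccc1 | starting material
4 | (R)-benzyl glycidyl ether; (2R)-2-[(benzyloxy)methyl]oxirane | C1O[C@H]1COCc1ccccc1 | starting material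
5 | [4-(benzyloxy)-3-methoxyphenyl]magnesium bromide | COc1cc([Mg]Br)ccc1OCc1ccccc1 | intermediate (not isolated)
6 | (2R)-1-(benzyloxy)-3-[4-(benzyloxy)-3-methoxyphenyl]propan-2-ol | COc1cc(C[C@@H](O)COCc2ccccc2)ccc1OCc1ccccc1 | intermediate
7 | 3'-O-[(2S)-1-(benzyloxy)-3-(4-(benzyloxy)-3-methoxyphenyl)propan-2-yl]-3,7,4'-tri-O-(methoxymethyl)quercetin | COCOc1ccc(-c2oc3cc(OCOC)cc(O)c3c(=O)c2OCOC)cc1O[C@@H](Cc1ccc(OCc2ccccc2)c(OC)c1)COCc1ccccc1 | intermediate
8 | 3'-O-[(2S)-1-hydroxy-3-(4-hydroxy-3-methoxyphenyl)propan-2-yl]-3,7,4'-tri-O-(methoxymethyl)quercetin | COCOc1ccc(-c2oc3cc(OCOC)cc(O)c3c(=O)c2OCOC)cc1O[C@@H](Cc1ccc(O)c(OC)c1)CO | intermediate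
9 | MOM-protected quinone methide: 3'-O-[(2S)-1-hydroxy-3-(3-methoxy-4-oxocyclohexa-2,5-dien-1-ylidene)propan-2-yl]-3,7,4'-tri-O-(methoxymethyl)quercetin (exocyclic C=C geometry not defined) | COCOc1ccc(-c2oc3cc(OCOC)cc(O)c3c(=O)c2OCOC)cc1O[C@@H](C=C1C=CC(=O)C(OC)=C1)CO | intermediate (not isolated)
10 | benzylic methyl ether: 3'-O-[(1RS,2R)-3-hydroxy-1-(4-hydroxy-3-methoxyphenyl)-1-methoxypropan-2-yl]-3,7,4'-tri-O-(methoxymethyl)quercetin (C7'' epimers) | COCOc1ccc(-c2oc3cc(OCOC)cc(O)c3c(=O)c2OCOC)cc1O[C@@H](C(OC)c1ccc(O)c(OC)c1)CO | intermediate (not isolated)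
11 | free-phenol quinone methide: 3'-O-[(2S)-1-hydroxy-3-(3-methoxy-4-oxocyclohexa-2,5-dien-1-ylidene)propan-2-yl]quercetin (O-protonated under the acidic conditions) | Oc1ccc(-c2oc3cc(O)cc(O)c3c(=O)c2O)cc1O[C@@H](C=C1C=CC(=O)C(OC)=C1)CO | intermediate (not isolated)
12 | 3,5,7-trihydroxy-2-[(2R,3R)-2-(4-hydroxy-3-methoxyphenyl)-3-(hydroxymethyl)-2,3-dihydro-1,4-benzodioxin-6-yl]-4H-chromen-4-one (trans; CNP0110568.1) | COc1cc([C@H]2Oc3ccc(-c4oc5cc(O)cc(O)c5c(=O)c4O)cc3O[C@@H]2CO)ccc1O | target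

**Step count and risks**

Total steps: 5. Longest linear sequence: 4 steps (1 → 3 → 4 → 5, or 2 → 3 → 4 → 5).

Three steps most likely to fail:

Step 5 (one-flask dehydrogenation, deprotection and quinone methide closure). The risks are loss of H-8'' from the quinone methide or benzylic cation (enol ether, erosion of ee), attack of DDQ on the flavonoid, and incomplete closure. The fallback builds the dioxane on a vanillin-type ring before the flavonol exists. It sets out from 6. Mitsunobu reaction of 6 with commercial 4-(benzyloxy)-3-hydroxybenzaldehyde (PPh3, DIAD, THF) gives 4-(benzyloxy)-3-{[(2S)-1-(benzyloxy)-3-(4-(benzyloxy)-3-methoxyphenyl)propan-2-yl]oxy}benzaldehyde F1. BCl3 with pentamethylbenzene (CH2Cl2, −78 °C) removes the three benzyl groups without touching the aldehyde and gives 4-hydroxy-3-{[(2S)-1-hydroxy-3-(4-hydroxy-3-methoxyphenyl)propan-2-yl]oxy}benzaldehyde F2. DDQ in dioxane, then catalytic TsOH, oxidises only the 4-alkylguaiacol; the free para-hydroxyl closes the ring directly to (2R,3R)-2-(4-hydroxy-3-methoxyphenyl)-3-(hydroxymethyl)-2,3-dihydro-1,4-benzodioxine-6-carbaldehyde F3. Claisen–Schmidt condensation with 1-[2-hydroxy-4,6-bis(methoxymethoxy)phenyl]ethanone (KOH, EtOH) gives the (E)-2'-hydroxy-4',6'-bis(methoxymethoxy)chalcone F4. Algar–Flynn–Oyamada oxidation (H2O2, NaOH, MeOH) gives the 5,7-bis-O-(methoxymethyl) ether of the target F5. HCl in MeOH then comes back to the route at 12.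

Step 3 (Mitsunobu etherification). The risks are the hindered ortho-substituted phenol and E2 elimination of the homobenzylic alcohol to the styrene. The fallback replaces the redox condensation by a pre-formed electrophile. It sets out from 6, which with Tf2O and 2,6-lutidine (CH2Cl2, −78 °C) gives, with retention, (2R)-1-(benzyloxy)-3-[4-(benzyloxy)-3-methoxyphenyl]propan-2-yl trifluoromethanesulfonate F6. This is displaced by the caesium 3'-phenoxide of 2 (Cs2CO3, DMF, −20 °C → rt) in an SN2 reaction with the same single inversion, and comes back to the route at 7.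

Step 1 (selective tris-MOM protection). The risk is a mixture of di-, tri- and tetra-ethers. The fallback directs the protection through a catechol ketal. It sets out from 1, which with dichlorodiphenylmethane (diphenyl ether, 175 °C) gives 2-(2,2-diphenyl-1,3-benzodioxol-5-yl)-3,5,7-trihydroxy-4H-chromen-4-one F7. MOMCl (2.2 equiv) and K2CO3 give 2-(2,2-diphenyl-1,3-benzodioxol-5-yl)-5-hydroxy-3,7-bis(methoxymethoxy)-4H-chromen-4-one F8. Hydrogenolysis of the ketal (H2, Pd(OH)2/C, THF–MeOH) gives 3,7-di-O-(methoxymethyl)quercetin F9. One equivalent of MOMCl (K2CO3, acetone, −10 °C) then etherifies the more acidic 4'-OH and comes back to the route at 2.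

**Further compounds**

F1 | step 5 | 4-(benzyloxy)-3-{[(2S)-1-(benzyloxy)-3-(4-(benzyloxy)-3-methoxyphenyl)propan-2-yl]oxy}benzaldehyde | O=Cc1ccc(OCc2ccccc2)c(O[C@@H](Cc2ccc(OCc3ccccc3)c(OC)c2)COCc2ccccc2)c1
F2 | step 5 | 4-hydroxy-3-{[(2S)-1-hydroxy-3-(4-hydroxy-3-methoxyphenyl)propan-2-yl]oxy}benzaldehyde | O=Cc1ccc(O)c(O[C@@H](Cc2ccc(O)c(OC)c2)CO)c1
F3 | step 5 | (2R,3R)-2-(4-hydroxy-3-methoxyphenyl)-3-(hydroxymethyl)-2,3-dihydro-1,4-benzodioxine-6-carbaldehyde | COc1cc([C@H]2Oc3ccc(C=O)cc3O[C@@H]2CO)ccc1O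
F4 | step 5 | (E)-1-[2-hydroxy-4,6-bis(methoxymethoxy)phenyl]-3-[(2R,3R)-2-(4-hydroxy-3-methoxyphenyl)-3-(hydroxymethyl)-2,3-dihydro-1,4-benzodioxin-6-yl]prop-2-en-1-one | COc1cc([C@H]2Oc3ccc(/C=C/C(=O)c4c(O)cc(OCOC)cc4OCOC)cc3O[C@@H]2CO)ccc1O
F5 | step 5 | 3-hydroxy-2-[(2R,3R)-2-(4-hydroxy-3-methoxyphenyl)-3-(hydroxymethyl)-2,3-dihydro-1,4-benzodioxin-6-yl]-5,7-bis(methoxymethoxy)-4H-chromen-4-one | COc1cc([C@H]2Oc3ccc(-c4oc5cc(OCOC)cc(OCOC)c5c(=O)c4O)cc3O[C@@H]2CO)ccc1O
F6 | step 3 | (2R)-1-(benzyloxy)-3-[4-(benzyloxy)-3-methoxyphenyl]propan-2-yl trifluoromethanesulfonate | COc1cc(C[C@@H](OS(=O)(=O)C(F)(F)F)COCc2ccccc2)ccc1OCc1ccccc1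
F7 | step 1 | 2-(2,2-diphenyl-1,3-benzodioxol-5-yl)-3,5,7-trihydroxy-4H-chromen-4-one | O=c1c(O)c(-c2ccc3OC(c4ccccc4)(c4ccccc4)Oc3c2)oc2cc(O)cc(O)c12
F8 | step 1 | 2-(2,2-diphenyl-1,3-benzodioxol-5-yl)-5-hydroxy-3,7-bis(methoxymethoxy)-4H-chromen-4-one | O=c1c(OCOC)c(-c2ccc3OC(c4ccccc4)(c4ccccc4)Oc3c2)oc2cc(OCOC)cc(O)c12
F9 | step 1 | 3,7-di-O-(methoxymethyl)quercetin; 2-(3,4-dihydroxyphenyl)-5-hydroxy-3,7-bis(methoxymethoxy)-4H-chromen-4-one | O=c1c(OCOC)c(-c2ccc(O)c(O)c2)oc2cc(OCOC)cc(O)c12
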